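## Retrosynthetic overview

1. Both trans‑2,3‑diaryl‑2,3‑dihydrobenzofuran rings are opened at O1–C2. Each is closed by a phenoxide adding intramolecularly (oxa‑Michael, 1,6‑addition) to a para‑quinone methide released from a silyl‑masked 4‑hydroxybenzylic acetate.
2. The Z‑stilbene comes from a diarylalkyne (Sonogashira coupling, then cis semi‑hydrogenation). The two benzylic acetates come from a dialdehyde plus an aryl Grignard reagent, and the dialdehyde from a bis‑nitro compound by a Nef reaction.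
3. The two diarylmethine centres (C‑3 of each dihydrofuran) are set by two catalyst‑controlled rhodium‑catalysed conjugate arylations of (E)‑nitroalkenes; the second one joins the two main fragments.
4. Fragments: ring B nitroalkene from 5‑bromo‑o‑vanillin, resorcinol boronate from 5‑bromoresorcinol, ring A nitroalkene from 1‑bromo‑3,5‑dimethoxybenzene, aryl Grignard and arylalkyne from 4‑bromophenol.
5. Order of ring formation: no ring is formed until the last step, where the dihydrofuran on ring B and the dihydrofuran on ring A close together, each trans.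

Assumption: the SMILES is taken literally (ring B is a 7‑hydroxy‑2,3‑dihydrobenzofuran joined through C‑5), and the (1S,4S)‑diene–rhodium catalyst is taken to arylate the Re face of C‑β of an (E)‑β‑aryl nitroalkene (its antipode the Si face); if the first run shows the reverse sense, the two ligand antipodes are exchanged.

Abbreviations: TIPS = triisopropylsilyl, TIPSO = triisopropylsilyloxy, TBS = tert‑butyldimethylsilyl, TBSO = tert‑butyldimethylsilyloxy, diene L = 2,5‑diphenylbicyclo[2.2.2]octa‑2,5‑diene, ring A = the resorcinol‑derived ring that carries the styryl arm, ring B = the catechol‑derived central ring.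

## Route

Step 1
Reactants: 1 4‑bromophenol
Product: 2 (4‑bromophenoxy)triisopropylsilane
Conditions: TIPSCl (1.1 equiv), imidazole (2 equiv), DMF, rt
Reagents that add atoms: chlorotriisopropylsilane, CC(C)[Si](Cl)(C(C)C)C(C)C
Why: Imidazole‑mediated O‑silylation of a phenol; the TIPS ether tolerates Mg insertion, Pd coupling and brief carbonate/methanol.

Step 2
Reactants: 2 (4‑bromophenoxy)triisopropylsilane
Product: 3 [4‑(triisopropylsilyloxy)phenyl]magnesium bromide (titrated THF solution, about 0.5 M)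
Conditions: Mg turnings (1.3 equiv), I2 (cat.), THF, 45 °C
Reagents that add atoms: magnesium, [Mg]
Why: Grignard formation by Mg insertion into the aryl bromide; the hindered aryl silyl ether is inert to the organomagnesium.

Step 3
Reactants: 2 (4‑bromophenoxy)triisopropylsilane; 4 ethynyltrimethylsilane
Product: 5 triisopropyl{4‑[(trimethylsilyl)ethynyl]phenoxy}silane
Conditions: PdCl2(PPh3)2 (2 mol %), CuI (4 mol %), Et3N, 75 °C
Reagents that add atoms: none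
Why: Sonogashira coupling of the aryl bromide with the terminal alkyne.

Step 4
Reactants: 5 triisopropyl{4‑[(trimethylsilyl)ethynyl]phenoxy}silane
Product: 6 (4‑ethynylphenoxy)triisopropylsilane
Conditions: K2CO3 (0.2 equiv), MeOH/THF 1:1, rt, 1 h
Reagents that add atoms: none
Why: Base‑catalysed methanolysis (protodesilylation) of the C(sp)–SiMe3 bond is much faster than cleavage of the aryl O–TIPS ether.

Step 5
Reactants: 7 5‑bromobenzene‑1,3‑diol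
Product: 8 1‑bromo‑3,5‑bis(triisopropylsilyloxy)benzene
Conditions: TIPSCl (2.4 equiv), imidazole (4 equiv), DMF, rt
Reagents that add atoms: chlorotriisopropylsilane, CC(C)[Si](Cl)(C(C)C)C(C)C
Why: Double O‑silylation of the resorcinol.

Step 6
Reactants: 8 1‑bromo‑3,5‑bis(triisopropylsilyloxy)benzene
Product: 9 2‑[3,5‑bis(triisopropylsilyloxy)phenyl]‑4,4,5,5‑tetramethyl‑1,3,2‑dioxaborolane
Conditions: B2pin2 (1.2 equiv), PdCl2(dppf) (3 mol %), KOAc (3 equiv), 1,4‑dioxane, 90 °C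
Reagents that add atoms: bis(pinacolato)diboron, CC1(C)OB(OC1(C)C)B1OC(C)(C)C(C)(C)O1
Why: Miyaura borylation of the aryl bromide under anhydrous acetate conditions that leave aryl silyl ethers intact.

Step 7
Reactants: 10 1‑bromo‑3,5‑dimethoxybenzene
Product: 12 2‑bromo‑4,6‑dimethoxybenzaldehyde, via iminium chloride 11 (not isolated)
Conditions: POCl3 (1.5 equiv), DMF, 0 °C to 90 °C; then H2O, 0 °C
Reagents that add atoms: N,N‑dimethylformamide, CN(C)C=O; water, O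
Why: Vilsmeier–Haack formylation para to one methoxy and ortho to the other (the position between the two methoxy groups is more hindered); the iminium is hydrolysed on work‑up.

Step 8
Reactants: 12 2‑bromo‑4,6‑dimethoxybenzaldehyde
Product: 13 2‑bromo‑4,6‑dihydroxybenzaldehyde
Conditions: BBr3 (3 equiv), CH2Cl2, −78 °C to rt; then H2O, 0 °C
Reagents that add atoms: none
Why: Lewis‑acid cleavage of both aryl methyl ethers by BBr3; aldehyde and aryl bromide survive.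

Step 9
Reactants: 13 2‑bromo‑4,6‑dihydroxybenzaldehyde; 14 nitromethane
Product: 15 5‑bromo‑4‑[(E)‑2‑nitroethenyl]benzene‑1,3‑diol
Conditions: 14 (5 equiv), NH4OAc (0.5 equiv), AcOH, 100 °C, N2
Reagents that add atoms: none
Why: Henry (nitroaldol) condensation with in situ dehydration gives the thermodynamically favoured E‑nitroalkene.

Step 10
Reactants: 15 5‑bromo‑4‑[(E)‑2‑nitroethenyl]benzene‑1,3‑diol
Product: 16 1‑bromo‑2‑[(E)‑2‑nitroethenyl]‑3,5‑bis(triisopropylsilyloxy)benzene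
Conditions: TIPSOTf (2.4 equiv), 2,6‑lutidine (3 equiv), CH2Cl2, 0 °C
Reagents that add atoms: triisopropylsilyl trifluoromethanesulfonate, CC(C)[Si](OS(=O)(=O)C(F)(F)F)(C(C)C)C(C)C
Why: Silyl triflate with a non‑nucleophilic base silylates both phenols without conjugate addition to the nitroalkene.

Step 11
Reactants: 17 5‑bromo‑2‑hydroxy‑3‑methoxybenzaldehyde
Product: 18 5‑bromo‑2,3‑dihydroxybenzaldehyde
Conditions: BBr3 (2.5 equiv), CH2Cl2, −78 °C to 0 °C; then H2O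
Reagents that add atoms: none
Why: BBr3 demethylation of the aryl methyl ether to the catechol.

Step 12
Reactants: 18 5‑bromo‑2,3‑dihydroxybenzaldehyde; 14 nitromethane
Product: 19 5‑bromo‑3‑[(E)‑2‑nitroethenyl]benzene‑1,2‑diol
Conditions: 14 (5 equiv), NH4OAc (0.5 equiv), AcOH, 90 °C, N2
Reagents that add atoms: none
Why: Henry condensation–dehydration of the salicylaldehyde to the E‑nitroalkene.

Step 13
Reactants: 19 5‑bromo‑3‑[(E)‑2‑nitroethenyl]benzene‑1,2‑diol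
Product: 20 5‑bromo‑1,2‑bis(tert‑butyldimethylsilyloxy)‑3‑[(E)‑2‑nitroethenyl]benzene
Conditions: TBSOTf (2.4 equiv), 2,6‑lutidine (3 equiv), CH2Cl2, 0 °C
Reagents that add atoms: tert‑butyldimethylsilyl trifluoromethanesulfonate, CC(C)(C)[Si](C)(C)OS(=O)(=O)C(F)(F)F
Why: Bis‑silylation of the catechol; TBS is chosen here because two neighbouring TIPS groups would be too crowded.

Step 14
Reactants: 20 5‑bromo‑1,2‑bis(TBSO)‑3‑[(E)‑2‑nitroethenyl]benzene; 9 aryl pinacol boronate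
Product: 21 5‑bromo‑1,2‑bis(TBSO)‑3‑{(1R)‑1‑[3,5‑bis(TIPSO)phenyl]‑2‑nitroethyl}benzene
Conditions: 9 (1.5 equiv), [RhCl(C2H4)2]2 (2.5 mol %), (1S,4S)‑L (5.5 mol %), KOH (10 mol %), 1,4‑dioxane/H2O 10:1, 40 °C
Reagents that add atoms: none
Why: Hayashi–Miyaura rhodium‑catalysed asymmetric conjugate arylation; the diene‑bound aryl–rhodium adds to the Re face of C‑β and sets the (R) diarylmethine (later C‑3 of the dihydrofuran on ring B), with the aryl bromide and silyl ethers inert.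

Step 15
Reactants: 21 (R)‑bromide
Product: 22 2‑{3,4‑bis(TBSO)‑5‑[(1R)‑1‑[3,5‑bis(TIPSO)phenyl]‑2‑nitroethyl]phenyl}‑4,4,5,5‑tetramethyl‑1,3,2‑dioxaborolane
Conditions: B2pin2 (1.3 equiv), PdCl2(dppf) (3 mol %), KOAc (3 equiv), 1,4‑dioxane, 85 °C
Reagents that add atoms: bis(pinacolato)diboron, CC1(C)OB(OC1(C)C)B1OC(C)(C)C(C)(C)O1
Why: Miyaura borylation of the unhindered aryl bromide; weak anhydrous acetate base leaves the nitroalkane, the stereocentre and the silyl ethers untouched.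

Step 16
Reactants: 22 aryl pinacol boronate; 16 ring A nitroalkene
Product: 23 1‑bromo‑2‑[(1S)‑1‑{3,4‑bis(TBSO)‑5‑[(1R)‑1‑[3,5‑bis(TIPSO)phenyl]‑2‑nitroethyl]phenyl}‑2‑nitroethyl]‑3,5‑bis(TIPSO)benzene
Conditions: 16 (1.6 equiv), [RhCl(C2H4)2]2 (4 mol %), (1R,4R)‑L (9 mol %), KOH (10 mol %), 1,4‑dioxane/H2O 10:1, 50 °C
Reagents that add atoms: none
Why: Second Hayashi–Miyaura conjugate arylation, which joins the two fragments; the antipodal diene delivers the aryl group to the Si face of C‑β and sets the (S) diarylmethine (later C‑3 of the dihydrofuran on ring A) under catalyst control, independent of the remote centre.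

Step 17
Reactants: 23 bis‑nitro compound
Product: 25 (2S)‑2‑[2‑bromo‑4,6‑bis(TIPSO)phenyl]‑2‑{3,4‑bis(TBSO)‑5‑[(1R)‑1‑[3,5‑bis(TIPSO)phenyl]‑2‑oxoethyl]phenyl}acetaldehyde, via dipotassium bis‑nitronate 24 (not isolated)
Conditions: KOtBu (2.05 equiv), THF, −40 °C; then DMDO (2.4 equiv, acetone solution), −40 °C to 0 °C; pH 7 buffer; crude dialdehyde used at once
Reagents that add atoms: dimethyldioxirane, CC1(C)OO1
Why: Oxidative Nef reaction: each nitronate C=N is oxidised by the dioxirane to the aldehyde with loss of nitrite under near‑neutral, cold conditions that leave the two α‑diaryl centres untouched.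

Step 18
Reactants: 25 dialdehyde; 3 aryl Grignard reagent
Product: 27 (2S)‑2‑[2‑bromo‑4,6‑bis(TIPSO)phenyl]‑2‑{3‑[(1R)‑2‑acetoxy‑1‑[3,5‑bis(TIPSO)phenyl]‑2‑[4‑(TIPSO)phenyl]ethyl]‑4,5‑bis(TBSO)phenyl}‑1‑[4‑(TIPSO)phenyl]ethyl acetate (epimer mixture at both acetoxy carbons), via bis(bromomagnesium alkoxide) 26 (not isolated)
Conditions: 3 (3 equiv), LaCl3·2LiCl (2 equiv), THF, −78 °C; then Ac2O (8 equiv), DMAP (0.2 equiv), −78 °C to rt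
Reagents that add atoms: acetic anhydride, CC(=O)OC(C)=O
Why: Grignard 1,2‑addition (the lanthanum salt suppresses enolisation) followed by in situ O‑acetylation of the alkoxides; the two new carbinol centres are formed unselectively and are erased in step 21.

Step 19
Reactants: 27 bis‑acetate aryl bromide; 6 (4‑ethynylphenoxy)triisopropylsilane
Product: 28 (2S)‑2‑{2‑[[4‑(TIPSO)phenyl]ethynyl]‑4,6‑bis(TIPSO)phenyl}‑2‑{3‑[(1R)‑2‑acetoxy‑1‑[3,5‑bis(TIPSO)phenyl]‑2‑[4‑(TIPSO)phenyl]ethyl]‑4,5‑bis(TBSO)phenyl}‑1‑[4‑(TIPSO)phenyl]ethyl acetate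
Conditions: 6 (1.5 equiv), PdCl2(PhCN)2 (5 mol %), P(t‑Bu)3 (10 mol %), CuI (5 mol %), HN(i‑Pr)2 (3 equiv), 1,4‑dioxane, rt to 45 °C
Reagents that add atoms: none
Why: Sonogashira coupling with a bulky electron‑rich phosphine that activates the ortho‑substituted aryl bromide near room temperature, so the benzylic acetates and silyl ethers survive.

Step 20
Reactants: 28 diarylalkyne
Product: 29 (2S)‑2‑{2‑[(Z)‑2‑[4‑(TIPSO)phenyl]ethenyl]‑4,6‑bis(TIPSO)phenyl}‑2‑{3‑[(1R)‑2‑acetoxy‑1‑[3,5‑bis(TIPSO)phenyl]‑2‑[4‑(TIPSO)phenyl]ethyl]‑4,5‑bis(TBSO)phenyl}‑1‑[4‑(TIPSO)phenyl]ethyl acetate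
Conditions: H2 (1 atm), Pd/CaCO3 poisoned with Pb(OAc)2 (10 wt %), quinoline (0.5 equiv), EtOAc, rt, stopped after 1.0 equiv H2
Reagents that add atoms: none
Why: Syn semi‑hydrogenation of the alkyne on the poisoned palladium surface gives the Z‑stilbene without hydrogenolysis of the benzylic acetates.

Step 21
Reactants: 29 Z‑stilbene bis‑acetate
Product: 32 (2S,3S)‑3‑[(2R,3R)‑3‑(3,5‑dihydroxyphenyl)‑7‑hydroxy‑2‑(4‑hydroxyphenyl)‑2,3‑dihydro‑1‑benzofuran‑5‑yl]‑2‑(4‑hydroxyphenyl)‑4‑[(Z)‑2‑(4‑hydroxyphenyl)ethenyl]‑2,3‑dihydro‑1‑benzofuran‑6‑ol (the target), via nonaphenol bis‑acetate 30 (not isolated), via bis(quinone methide) 31 (not isolated)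
Conditions: TBAF (12 equiv), THF, 0 °C to rt, argon, dark; then 1 M HCl to pH 5
Reagents that add atoms: none
Why: Fluoride removes all nine silyl groups, each 4‑oxidobenzylic acetate undergoes 1,6‑elimination to a para‑quinone methide, and the neighbouring phenoxide closes each ring by a 5‑exo intramolecular oxa‑Michael (1,6‑conjugate) addition; the reversible closure places each new C‑2 aryl trans to the fixed C‑3 aryl, giving 2S on ring A and 2R on ring B.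

## Compound list

1 | 4‑bromophenol | Oc1ccc(Br)cc1 | starting material
2 | (4‑bromophenoxy)triisopropylsilane | CC(C)[Si](Oc1ccc(Br)cc1)(C(C)C)C(C)C | intermediate
3 | [4‑(triisopropylsilyloxy)phenyl]magnesium bromide | CC(C)[Si](Oc1ccc([Mg]Br)cc1)(C(C)C)C(C)C | intermediate
4 | ethynyltrimethylsilane | C#C[Si](C)(C)C | starting material
5 | triisopropyl{4‑[(trimethylsilyl)ethynyl]phenoxy}silane | CC(C)[Si](Oc1ccc(C#C[Si](C)(C)C)cc1)(C(C)C)C(C)C | intermediate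
6 | (4‑ethynylphenoxy)triisopropylsilane | CC(C)[Si](Oc1ccc(C#C)cc1)(C(C)C)C(C)C | intermediate
7 | 5‑bromobenzene‑1,3‑diol | Oc1cc(O)cc(Br)c1 | starting material
8 | 1‑bromo‑3,5‑bis(triisopropylsilyloxy)benzene | Brc1cc(O[Si](C(C)C)(C(C)C)C(C)C)cc(O[Si](C(C)C)(C(C)C)C(C)C)c1 | intermediate
9 | 2‑[3,5‑bis(triisopropylsilyloxy)phenyl]‑4,4,5,5‑tetramethyl‑1,3,2‑dioxaborolane | CC1(C)OB(OC1(C)C)c2cc(O[Si](C(C)C)(C(C)C)C(C)C)cc(O[Si](C(C)C)(C(C)C)C(C)C)c2 | intermediate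
10 | 1‑bromo‑3,5‑dimethoxybenzene | COc1cc(OC)cc(Br)c1 | starting material
11 | N‑[(2‑bromo‑4,6‑dimethoxyphenyl)methylidene]‑N‑methylmethanaminium chloride | COc1cc(OC)c(C=[N+](C)C)c(Br)c1.[Cl-] | intermediate
12 | 2‑bromo‑4,6‑dimethoxybenzaldehyde | COc1cc(OC)c(C=O)c(Br)c1 | intermediate
13 | 2‑bromo‑4,6‑dihydroxybenzaldehyde | Oc1cc(O)c(C=O)c(Br)c1 | intermediate
14 | nitromethane | C[N+](=O)[O-] | starting material
15 | 5‑bromo‑4‑[(E)‑2‑nitroethenyl]benzene‑1,3‑diol | Oc1cc(O)c(/C=C/[N+](=O)[O-])c(Br)c1 | intermediate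
16 | 1‑bromo‑2‑[(E)‑2‑nitroethenyl]‑3,5‑bis(triisopropylsilyloxy)benzene | [O-][N+](=O)/C=C/c1c(Br)cc(O[Si](C(C)C)(C(C)C)C(C)C)cc1O[Si](C(C)C)(C(C)C)C(C)C | intermediate
17 | 5‑bromo‑2‑hydroxy‑3‑methoxybenzaldehyde | COc1cc(Br)cc(C=O)c1O | starting material
18 | 5‑bromo‑2,3‑dihydroxybenzaldehyde | Oc1cc(Br)cc(C=O)c1O | intermediate
19 | 5‑bromo‑3‑[(E)‑2‑nitroethenyl]benzene‑1,2‑diol | Oc1cc(Br)cc(/C=C/[N+](=O)[O-])c1O | intermediate
20 | 5‑bromo‑1,2‑bis(tert‑butyldimethylsilyloxy)‑3‑[(E)‑2‑nitroethenyl]benzene | [O-][N+](=O)/C=C/c1cc(Br)cc(O[Si](C)(C)C(C)(C)C)c1O[Si](C)(C)C(C)(C)C | intermediate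
21 | 5‑bromo‑1,2‑bis(TBSO)‑3‑{(1R)‑1‑[3,5‑bis(TIPSO)phenyl]‑2‑nitroethyl}benzene | Brc1cc(O[Si](C)(C)C(C)(C)C)c(O[Si](C)(C)C(C)(C)C)c(c1)[C@@H](c2cc(O[Si](C(C)C)(C(C)C)C(C)C)cc(O[Si](C(C)C)(C(C)C)C(C)C)c2)C[N+](=O)[O-] | intermediate
22 | 2‑{3,4‑bis(TBSO)‑5‑[(1R)‑1‑[3,5‑bis(TIPSO)phenyl]‑2‑nitroethyl]phenyl}‑4,4,5,5‑tetramethyl‑1,3,2‑dioxaborolane | CC1(C)OB(OC1(C)C)c2cc(O[Si](C)(C)C(C)(C)C)c(O[Si](C)(C)C(C)(C)C)c(c2)[C@@H](c3cc(O[Si](C(C)C)(C(C)C)C(C)C)cc(O[Si](C(C)C)(C(C)C)C(C)C)c3)C[N+](=O)[O-] | intermediate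
23 | 1‑bromo‑2‑[(1S)‑1‑{3,4‑bis(TBSO)‑5‑[(1R)‑1‑[3,5‑bis(TIPSO)phenyl]‑2‑nitroethyl]phenyl}‑2‑nitroethyl]‑3,5‑bis(TIPSO)benzene | Brc1cc(O[Si](C(C)C)(C(C)C)C(C)C)cc(O[Si](C(C)C)(C(C)C)C(C)C)c1[C@H](c2cc(O[Si](C)(C)C(C)(C)C)c(O[Si](C)(C)C(C)(C)C)c(c2)[C@@H](c3cc(O[Si](C(C)C)(C(C)C)C(C)C)cc(O[Si](C(C)C)(C(C)C)C(C)C)c3)C[N+](=O)[O-])C[N+](=O)[O-] | intermediate
24 | dipotassium bis‑nitronate of 23 (both CH2NO2 groups as CH=NO2 K, same configuration) | Brc1cc(O[Si](C(C)C)(C(C)C)C(C)C)cc(O[Si](C(C)C)(C(C)C)C(C)C)c1[C@H](c2cc(O[Si](C)(C)C(C)(C)C)c(O[Si](C)(C)C(C)(C)C)c(c2)[C@@H](c3cc(O[Si](C(C)C)(C(C)C)C(C)C)cc(O[Si](C(C)C)(C(C)C)C(C)C)c3)C=[N+]([O-])[O-])C=[N+]([O-])[O-].[K+].[K+] | intermediate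
25 | (2S)‑2‑[2‑bromo‑4,6‑bis(TIPSO)phenyl]‑2‑{3,4‑bis(TBSO)‑5‑[(1R)‑1‑[3,5‑bis(TIPSO)phenyl]‑2‑oxoethyl]phenyl}acetaldehyde | Brc1cc(O[Si](C(C)C)(C(C)C)C(C)C)cc(O[Si](C(C)C)(C(C)C)C(C)C)c1[C@H](c2cc(O[Si](C)(C)C(C)(C)C)c(O[Si](C)(C)C(C)(C)C)c(c2)[C@@H](c3cc(O[Si](C(C)C)(C(C)C)C(C)C)cc(O[Si](C(C)C)(C(C)C)C(C)C)c3)C=O)C=O | intermediate
26 | bis(bromomagnesium alkoxide) from addition of 3 to both aldehydes of 25 (carbinol carbons unselective) | Brc1cc(O[Si](C(C)C)(C(C)C)C(C)C)cc(O[Si](C(C)C)(C(C)C)C(C)C)c1[C@H](c2cc(O[Si](C)(C)C(C)(C)C)c(O[Si](C)(C)C(C)(C)C)c(c2)[C@@H](c3cc(O[Si](C(C)C)(C(C)C)C(C)C)cc(O[Si](C(C)C)(C(C)C)C(C)C)c3)C(O[Mg]Br)c4ccc(O[Si](C(C)C)(C(C)C)C(C)C)cc4)C(O[Mg]Br)c5ccc(O[Si](C(C)C)(C(C)C)C(C)C)cc5 | intermediate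
27 | (2S)‑2‑[2‑bromo‑4,6‑bis(TIPSO)phenyl]‑2‑{3‑[(1R)‑2‑acetoxy‑1‑[3,5‑bis(TIPSO)phenyl]‑2‑[4‑(TIPSO)phenyl]ethyl]‑4,5‑bis(TBSO)phenyl}‑1‑[4‑(TIPSO)phenyl]ethyl acetate (epimer mixture at both acetoxy carbons) | Brc1cc(O[Si](C(C)C)(C(C)C)C(C)C)cc(O[Si](C(C)C)(C(C)C)C(C)C)c1[C@H](c2cc(O[Si](C)(C)C(C)(C)C)c(O[Si](C)(C)C(C)(C)C)c(c2)[C@@H](c3cc(O[Si](C(C)C)(C(C)C)C(C)C)cc(O[Si](C(C)C)(C(C)C)C(C)C)c3)C(OC(C)=O)c4ccc(O[Si](C(C)C)(C(C)C)C(C)C)cc4)C(OC(C)=O)c5ccc(O[Si](C(C)C)(C(C)C)C(C)C)cc5 | intermediate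
28 | analogue of 27 with the ring A bromine replaced by a [4‑(TIPSO)phenyl]ethynyl group | CC(C)[Si](C(C)C)(C(C)C)Oc6ccc(cc6)C#Cc1cc(O[Si](C(C)C)(C(C)C)C(C)C)cc(O[Si](C(C)C)(C(C)C)C(C)C)c1[C@H](c2cc(O[Si](C)(C)C(C)(C)C)c(O[Si](C)(C)C(C)(C)C)c(c2)[C@@H](c3cc(O[Si](C(C)C)(C(C)C)C(C)C)cc(O[Si](C(C)C)(C(C)C)C(C)C)c3)C(OC(C)=O)c4ccc(O[Si](C(C)C)(C(C)C)C(C)C)cc4)C(OC(C)=O)c5ccc(O[Si](C(C)C)(C(C)C)C(C)C)cc5 | intermediate
29 | analogue of 28 with the alkyne reduced to the (Z)‑alkene | CC(C)[Si](C(C)C)(C(C)C)Oc6ccc(cc6)/C=C\c1cc(O[Si](C(C)C)(C(C)C)C(C)C)cc(O[Si](C(C)C)(C(C)C)C(C)C)c1[C@H](c2cc(O[Si](C)(C)C(C)(C)C)c(O[Si](C)(C)C(C)(C)C)c(c2)[C@@H](c3cc(O[Si](C(C)C)(C(C)C)C(C)C)cc(O[Si](C(C)C)(C(C)C)C(C)C)c3)C(OC(C)=O)c4ccc(O[Si](C(C)C)(C(C)C)C(C)C)cc4)C(OC(C)=O)c5ccc(O[Si](C(C)C)(C(C)C)C(C)C)cc5 | intermediate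
30 | nonaphenol bis‑acetate (29 with all nine silyl groups removed; present as phenoxides) | Oc6ccc(cc6)/C=C\c1cc(O)cc(O)c1[C@H](c2cc(O)c(O)c(c2)[C@@H](c3cc(O)cc(O)c3)C(OC(C)=O)c4ccc(O)cc4)C(OC(C)=O)c5ccc(O)cc5 | intermediate
31 | bis(para‑quinone methide) (30 after loss of both acetates; (S) at the ring A methine, (R) at the ring B methine) | Oc6ccc(cc6)/C=C\c1cc(O)cc(O)c1[C@H](c2cc(O)c(O)c(c2)[C@@H](c3cc(O)cc(O)c3)C=C4C=CC(=O)C=C4)C=C5C=CC(=O)C=C5 | intermediate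
32 | (2S,3S)‑3‑[(2R,3R)‑3‑(3,5‑dihydroxyphenyl)‑7‑hydroxy‑2‑(4‑hydroxyphenyl)‑2,3‑dihydro‑1‑benzofuran‑5‑yl]‑2‑(4‑hydroxyphenyl)‑4‑[(Z)‑2‑(4‑hydroxyphenyl)ethenyl]‑2,3‑dihydro‑1‑benzofuran‑6‑ol | Oc1ccc(/C=C\c2cc(O)cc3c2[C@H](c2cc(O)c4c(c2)[C@@H](c2cc(O)cc(O)c2)[C@H](c2ccc(O)cc2)O4)[C@@H](c2ccc(O)cc2)O3)cc1 | target

## Totals and risks

Total step count: 21.
Longest linear sequence: 11 steps (steps 11 to 21, from 17); the branches from 7, 10 and 1 are 10, 10 and 6 steps long.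

**Step 16 (conjugate arylation of the di‑ortho‑substituted nitroalkene 16).** The β‑carbon is flanked by bromine and a silyloxy group, so insertion may be slow and protodeboronation of 22 may win. The fallback reverses the polarity and forms the ring A–C‑3 bond by Friedel–Crafts attack of the free resorcinol. It sets out from 21. Palladium‑catalysed reductive carbonylation (Pd(OAc)2, di(1‑adamantyl)‑n‑butylphosphine, CO/H2, TMEDA, toluene, 100 °C) gives 3,4‑bis(TBSO)‑5‑[(1R)‑1‑[3,5‑bis(TIPSO)phenyl]‑2‑nitroethyl]benzaldehyde F1. Henry condensation with nitromethane 14 (NH4OAc cat., 60 °C) gives 1,2‑bis(TBSO)‑3‑[(1R)‑1‑[3,5‑bis(TIPSO)phenyl]‑2‑nitroethyl]‑5‑[(E)‑2‑nitroethenyl]benzene F2. A quinine‑ or quinidine‑derived bifunctional squaramide, the pseudoenantiomer that sets the new (S) centre being chosen by trial, then catalyses the enantioselective Friedel–Crafts (Michael‑type) addition of 5‑bromobenzene‑1,3‑diol 7 through its C‑4 to give 5‑bromo‑4‑[(1S)‑1‑{3,4‑bis(TBSO)‑5‑[(1R)‑1‑[3,5‑bis(TIPSO)phenyl]‑2‑nitroethyl]phenyl}‑2‑nitroethyl]benzene‑1,3‑diol F3. Silylation with TIPSOTf/2,6‑lutidine comes back to the route at 23.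

**Step 17 (double Nef reaction).** The α,α‑diaryl aldehydes are easily enolised, and the oxidant could over‑oxidise or touch the electron‑rich arenes. The fallback passes through non‑enolisable oxidation levels and sets out from 23. NaNO2/AcOH in DMSO at 35 °C converts both nitromethyl groups into carboxylic acids, giving (2S)‑2‑[2‑bromo‑4,6‑bis(TIPSO)phenyl]‑2‑{3,4‑bis(TBSO)‑5‑[(1R)‑carboxy[3,5‑bis(TIPSO)phenyl]methyl]phenyl}acetic acid F4. BH3·SMe2 in THF reduces it to (2S)‑2‑[2‑bromo‑4,6‑bis(TIPSO)phenyl]‑2‑{3,4‑bis(TBSO)‑5‑[(1R)‑1‑[3,5‑bis(TIPSO)phenyl]‑2‑hydroxyethyl]phenyl}ethanol F5. Dess–Martin periodinane buffered with NaHCO3 in CH2Cl2 at 0 °C oxidises the diol to the dialdehyde immediately before step 18, which comes back to the route at 25.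

**Step 21 (nine desilylations and two ring closures in one operation).** Possible failures are tautomerisation of a quinone methide to a triarylethene, intermolecular trapping, or incomplete closure on precious material. The fallback closes the rings earlier, on the bromide, and separates ring closure from the final deprotection. It sets out from 27. TBAF in THF (0 °C to rt) triggers the same double oxa‑Michael closure and gives (2S,3S)‑4‑bromo‑3‑[(2R,3R)‑3‑(3,5‑dihydroxyphenyl)‑7‑hydroxy‑2‑(4‑hydroxyphenyl)‑2,3‑dihydro‑1‑benzofuran‑5‑yl]‑2‑(4‑hydroxyphenyl)‑2,3‑dihydro‑1‑benzofuran‑6‑ol F6, which can be purified and checked for the trans,trans relationship. TBSOTf/2,6‑lutidine gives its hexakis(tert‑butyldimethylsilyl) ether F7. Sonogashira coupling with 6 under the step 19 conditions gives the diarylalkyne, the hexakis‑TBS ether carrying a [4‑(TIPSO)phenyl]ethynyl group at C‑4 F8. Semi‑hydrogenation as in step 20 gives the corresponding (Z)‑stilbene F9. TBAF buffered with AcOH then removes the seven silyl groups and comes back to the route at 32.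

Further compounds
F1 | step 16 | 3,4‑bis(TBSO)‑5‑[(1R)‑1‑[3,5‑bis(TIPSO)phenyl]‑2‑nitroethyl]benzaldehyde | O=Cc1cc(O[Si](C)(C)C(C)(C)C)c(O[Si](C)(C)C(C)(C)C)c(c1)[C@@H](c2cc(O[Si](C(C)C)(C(C)C)C(C)C)cc(O[Si](C(C)C)(C(C)C)C(C)C)c2)C[N+](=O)[O-]
F2 | step 16 | 1,2‑bis(TBSO)‑3‑[(1R)‑1‑[3,5‑bis(TIPSO)phenyl]‑2‑nitroethyl]‑5‑[(E)‑2‑nitroethenyl]benzene | [O-][N+](=O)/C=C/c1cc(O[Si](C)(C)C(C)(C)C)c(O[Si](C)(C)C(C)(C)C)c(c1)[C@@H](c2cc(O[Si](C(C)C)(C(C)C)C(C)C)cc(O[Si](C(C)C)(C(C)C)C(C)C)c2)C[N+](=O)[O-]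
F3 | step 16 | 5‑bromo‑4‑[(1S)‑1‑{3,4‑bis(TBSO)‑5‑[(1R)‑1‑[3,5‑bis(TIPSO)phenyl]‑2‑nitroethyl]phenyl}‑2‑nitroethyl]benzene‑1,3‑diol | Brc1cc(O)cc(O)c1[C@H](c2cc(O[Si](C)(C)C(C)(C)C)c(O[Si](C)(C)C(C)(C)C)c(c2)[C@@H](c3cc(O[Si](C(C)C)(C(C)C)C(C)C)cc(O[Si](C(C)C)(C(C)C)C(C)C)c3)C[N+](=O)[O-])C[N+](=O)[O-]
F4 | step 17 | (2S)‑2‑[2‑bromo‑4,6‑bis(TIPSO)phenyl]‑2‑{3,4‑bis(TBSO)‑5‑[(1R)‑carboxy[3,5‑bis(TIPSO)phenyl]methyl]phenyl}acetic acid | Brc1cc(O[Si](C(C)C)(C(C)C)C(C)C)cc(O[Si](C(C)C)(C(C)C)C(C)C)c1[C@H](c2cc(O[Si](C)(C)C(C)(C)C)c(O[Si](C)(C)C(C)(C)C)c(c2)[C@@H](c3cc(O[Si](C(C)C)(C(C)C)C(C)C)cc(O[Si](C(C)C)(C(C)C)C(C)C)c3)C(=O)O)C(=O)O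
F5 | step 17 | (2S)‑2‑[2‑bromo‑4,6‑bis(TIPSO)phenyl]‑2‑{3,4‑bis(TBSO)‑5‑[(1R)‑1‑[3,5‑bis(TIPSO)phenyl]‑2‑hydroxyethyl]phenyl}ethanol | Brc1cc(O[Si](C(C)C)(C(C)C)C(C)C)cc(O[Si](C(C)C)(C(C)C)C(C)C)c1[C@H](c2cc(O[Si](C)(C)C(C)(C)C)c(O[Si](C)(C)C(C)(C)C)c(c2)[C@@H](c3cc(O[Si](C(C)C)(C(C)C)C(C)C)cc(O[Si](C(C)C)(C(C)C)C(C)C)c3)CO)CO
F6 | step 21 | (2S,3S)‑4‑bromo‑3‑[(2R,3R)‑3‑(3,5‑dihydroxyphenyl)‑7‑hydroxy‑2‑(4‑hydroxyphenyl)‑2,3‑dihydro‑1‑benzofuran‑5‑yl]‑2‑(4‑hydroxyphenyl)‑2,3‑dihydro‑1‑benzofuran‑6‑ol | Brc2cc(O)cc3c2[C@H](c2cc(O)c4c(c2)[C@@H](c2cc(O)cc(O)c2)[C@H](c2ccc(O)cc2)O4)[C@@H](c2ccc(O)cc2)O3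
F7 | step 21 | hexakis(tert‑butyldimethylsilyl) ether of F6 | Brc2cc(O[Si](C)(C)C(C)(C)C)cc3c2[C@H](c2cc(O[Si](C)(C)C(C)(C)C)c4c(c2)[C@@H](c2cc(O[Si](C)(C)C(C)(C)C)cc(O[Si](C)(C)C(C)(C)C)c2)[C@H](c2ccc(O[Si](C)(C)C(C)(C)C)cc2)O4)[C@@H](c2ccc(O[Si](C)(C)C(C)(C)C)cc2)O3
F8 | step 21 | F7 with the bromine replaced by a [4‑(TIPSO)phenyl]ethynyl group | CC(C)[Si](C(C)C)(C(C)C)Oc1ccc(cc1)C#Cc2cc(O[Si](C)(C)C(C)(C)C)cc3c2[C@H](c2cc(O[Si](C)(C)C(C)(C)C)c4c(c2)[C@@H](c2cc(O[Si](C)(C)C(C)(C)C)cc(O[Si](C)(C)C(C)(C)C)c2)[C@H](c2ccc(O[Si](C)(C)C(C)(C)C)cc2)O4)[C@@H](c2ccc(O[Si](C)(C)C(C)(C)C)cc2)O3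
F9 | step 21 | F8 with the alkyne reduced to the (Z)‑alkene | CC(C)[Si](C(C)C)(C(C)C)Oc1ccc(cc1)/C=C\c2cc(O[Si](C)(C)C(C)(C)C)cc3c2[C@H](c2cc(O[Si](C)(C)C(C)(C)C)c4c(c2)[C@@H](c2cc(O[Si](C)(C)C(C)(C)C)cc(O[Si](C)(C)C(C)(C)C)c2)[C@H](c2ccc(O[Si](C)(C)C(C)(C)C)cc2)O4)[C@@H](c2ccc(O[Si](C)(C)C(C)(C)C)cc2)O3
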